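The ten-membered carbocycle is opened at C3–C4, where the C3 oxirane carbon sits directly on C4 of the Z-configured C4=C5 alkene; at the ketone level this bond is an acyl–alkenyl bond. A Liebeskind–Srogl coupling of a C3 ethyl thioester with a Z C4 alkenylstannane closes the ring as a C2-silyloxy enone under neutral conditions, without touching the base-sensitive C2 centre. The seco precursor already carries the trans C6/C7 lactone (with C13 as an acetoxymethyl group), the C8 epoxyangelate, the C9 acetate and the C1(10) enoate, so that only ketone reduction, mesylation and fluoride-triggered epoxide closure with unmasking of the methylene lactone remain.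

Key step: step 24

Remarks on the chemistry (assumptions):
- Atom numbers are the germacrane numbers of 38 (C1–C10 ring, C11–C13 lactone carbons, C14 ester carbon, C15 methyl).
- C2 of 38 has the spatial arrangement of (S)-glyceraldehyde when the aldehyde carbon becomes C1, so the (S)-configured acetonide ester 5 is the glycerate that is required.
- C11 is a stereocentre of no consequence from 23 to 37 (epimer mixture, left undefined in the SMILES); the two aldol centres of 16 and 17 are likewise transient.

Step 1
Reactants: 1 angelic acid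
Product: 2 angelyl alcohol
Conditions: LiAlH4, Et2O, 0 °C; then aqueous NaOH
Reagents that add atoms: none
Why: LiAlH4 reduction of the carboxylic acid to the primary alcohol should proceed at 0 °C without reducing or isomerising the trisubstituted Z alkene, and no stereocentre is formed.

Step 2
Reactants: 2 angelyl alcohol
Product: 3 [(2R,3S)-2,3-dimethyloxiran-2-yl]methanol
Conditions: Ti(OiPr)4 (cat.), D-(−)-diisopropyl tartrate, tBuOOH, 4 Å MS, CH2Cl2, −20 °C
Reagents that add atoms: tert-butyl hydroperoxide, CC(C)(C)OO
Why: Sharpless asymmetric epoxidation of the Z allylic alcohol, in which the D-tartrate titanium complex delivers oxygen to the alkene face that sets C2 as R and C3 as S, while the cis relation of the C3 methyl and the hydroxymethyl group follows from the Z alkene.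

Step 3
Reactants: 3 [(2R,3S)-2,3-dimethyloxiran-2-yl]methanol
Product: 4 (2S,3S)-epoxyangelic acid
Conditions: RuCl3·xH2O (cat.), NaIO4, MeCN/EtOAc/H2O, 0 °C to rt
Reagents that add atoms: sodium periodate, [Na+].[O-]I(=O)(=O)=O; water, O
Why: Ruthenium tetroxide oxidation (catalytic RuCl3 with NaIO4) should take the primary alcohol to the acid through the aldehyde hydrate without opening the oxirane, and the quaternary C2 cannot epimerise (its descriptor changes to S only through the priority rules).

Step 4
Reactants: 5 methyl (S)-2,2-dimethyl-1,3-dioxolane-4-carboxylate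
Product: 6 methyl (S)-glycerate
Conditions: AcCl (cat.), MeOH, rt
Reagents that add atoms: none
Why: Acid-catalysed transketalisation to methanol (acetonide cleavage) should free the diol without involving the stereocentre.

Step 5
Reactants: 6 methyl (S)-glycerate
Product: 7 methyl (S)-2,3-bis(tert-butyldimethylsilyloxy)propanoate
Conditions: TBSCl, imidazole, DMF, rt
Reagents that add atoms: tert-butyldimethylsilyl chloride, CC(C)(C)[Si](C)(C)Cl
Why: Imidazole-mediated silylation should protect both hydroxyls, the secondary ether later serving as the C2 oxygen and the primary one as the masked C3 carboxyl carbon.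

Step 6
Reactants: 7 methyl (S)-2,3-bis(tert-butyldimethylsilyloxy)propanoate
Product: 8 (S)-2,3-bis(tert-butyldimethylsilyloxy)propanal
Conditions: iBu2AlH, CH2Cl2, −78 °C; then aqueous potassium sodium tartrate
Reagents that add atoms: none
Why: Partial ester reduction with iBu2AlH stops at the aluminium hemiacetal at −78 °C and should give the α-silyloxy aldehyde, which is used at once so that the stereocentre is not lost.

Step 7
Reactants: 9 dimethyl 2,3-O-isopropylidene-L-tartrate
Product: 10 tartrate monoacid
Conditions: KOH (1.0 equiv), MeOH, 0 °C to rt; then HCl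
Reagents that add atoms: potassium hydroxide, [K+].[OH-]
Why: Monosaponification of the C2-symmetric diester should give a single monoacid, because the two esters are equivalent and the first carboxylate slows the second hydrolysis, with both stereocentres untouched.

Step 8
Reactants: 10 tartrate monoacid
Product: 12 diazoketone, via mixed carbonic anhydride 11 (not isolated)
Conditions: iBuOCOCl, N-methylmorpholine, THF, −20 °C; then CH2N2, Et2O, 0 °C
Reagents that add atoms: diazomethane, C=[N+]=[N-]
Why: First half of an Arndt–Eistert homologation, in which diazomethane is acylated by the mixed anhydride under conditions that should not epimerise the α-alkoxy carbon.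

Step 9
Reactants: 12 diazoketone
Product: 14 homologated diester, via ketene 13 (not isolated)
Conditions: PhCO2Ag (cat.), Et3N, MeOH, rt, dark
Reagents that add atoms: methanol, CO
Why: Wolff rearrangement, in which the dioxolanyl carbon migrates with retention to the ketene that methanol traps, so the future C9 keeps its configuration and gains the C10 methylene and the C14 methyl ester.

Step 10
Reactants: 14 homologated diester
Product: 15 dioxolane acid
Conditions: LiOH (1.0 equiv), THF/H2O, 0 °C; then HCl to pH 3
Reagents that add atoms: lithium hydroxide, [Li+].[OH-]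
Why: Saponification should select the ester on the dioxolane ring, which is activated by its α-oxygen, over the CH2CO2Me ester, and it frees the carboxyl group that later leaves as CO2.

Step 11
Reactants: 15 dioxolane acid; 8 (S)-2,3-bis(tert-butyldimethylsilyloxy)propanal
Product: 18 enoate acid, via aldol adduct 16 (not isolated), via acetylated adduct 17 (not isolated)
Conditions: LiN(iPr)2 (2.2 equiv), THF, −78 °C; 8; then Ac2O, −78 to 0 °C; then DBU, rt; aqueous work-up at pH 3–4
Reagents that add atoms: none
Why: Aldol condensation in three stages (addition of the carboxylate–ester enolate dianion at C10 to the aldehyde, acetylation, E1cB elimination with DBU) should give the trisubstituted enoate mainly as the E isomer with C2 trans to the ester and cis to C9, while the carboxylate blocks enolisation at C8 and the low temperature suppresses β-elimination of the ring oxygen.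

Step 12
Reactants: 18 enoate acid; 19 (S)-5-(hydroxymethyl)furan-2(5H)-one
Product: 20 lactone alcohol
Conditions: [Ir{dF(CF3)ppy}2(dtbbpy)]PF6 (1 mol%), K2HPO4, DMF, blue LEDs, rt
Reagents that add atoms: none
Why: Photoredox decarboxylative Giese addition, in which oxidation of the α-oxy carboxylate and loss of CO2 give the dioxolan-4-yl radical at C8 that adds to C7 of the butenolide anti to the C6 hydroxymethyl group (setting C7) and reacts trans to the C9 substituent on the dioxolane ring (setting C8), after which the lactone α-radical is reduced and protonated.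

Step 13
Reactants: 20 lactone alcohol
Product: 21 C5 aldehyde
Conditions: Dess–Martin periodinane, NaHCO3, CH2Cl2, 0 °C to rt
Reagents that add atoms: none
Why: Buffered Dess–Martin oxidation should convert the only free hydroxyl into the aldehyde without epimerising C6, and the aldehyde is used directly.

Step 14
Reactants: 21 C5 aldehyde
Product: 22 Z alkenyl iodide
Conditions: [Ph3PCH2CH3]I, nBuLi, THF, rt; I2, −78 °C; NaN(SiMe3)2, −20 °C; then 21, −78 °C
Reagents that add atoms: ethyltriphenylphosphonium iodide, CC[P+](c1ccccc1)(c1ccccc1)c1ccccc1.[I-]; iodine, II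
Why: Stork–Zhao olefination with the α-iodo ylide should install C4 and C15 as the Z iodoalkene (C6 cis to iodine) under kinetic control at −78 °C, where esters, lactone and ketal are tolerated.

Step 15
Reactants: 22 Z alkenyl iodide
Product: 24 acetoxymethyl lactone, via hydroxymethyl lactone 23 (not isolated)
Conditions: LiN(SiMe3)2 (1.05 equiv), THF, −78 °C; CH2O (THF solution); then Ac2O, −78 °C; AcOH quench
Reagents that add atoms: formaldehyde, C=O; acetic anhydride, CC(=O)OC(C)=O
Why: Aldol hydroxymethylation of the lactone enolate (the only CH2 alpha to a carbonyl, since C10 is now sp2) followed by in situ acetylation should install C13 as a β-acetoxy group that is a latent methylene, the new C11 centre being inconsequential.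

Step 16
Reactants: 24 acetoxymethyl lactone
Product: 25 8,9-diol
Conditions: Me2BBr, CH2Cl2, −78 °C; then aqueous NaHCO3
Reagents that add atoms: none
Why: Lewis-acid cleavage of the isopropylidene ketal with Me2BBr at −78 °C should free the syn 8,9-diol while the silyl ethers, esters and alkenyl iodide, which would not survive protic hydrolysis equally well, are left intact.

Step 17
Reactants: 25 8,9-diol
Product: 26 C9 acetate
Conditions: Ac2O (1.1 equiv), pyridine, DMAP (cat.), CH2Cl2, −40 °C
Reagents that add atoms: acetic anhydride, CC(=O)OC(C)=O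
Why: Kinetic acylation should take place at the C9 hydroxyl, which is allylic, β to the C14 ester and hence the more acidic and accessible one, in preference to the C8 hydroxyl that is flanked by the lactone ring carbon C7.

Step 18
Reactants: 26 C9 acetate; 4 (2S,3S)-epoxyangelic acid
Product: 28 C8 epoxyangelate, via Yamaguchi mixed anhydride 27 (not isolated)
Conditions: 4, 2,4,6-trichlorobenzoyl chloride, Et3N, toluene, rt; then 26, DMAP, toluene, rt
Reagents that add atoms: none
Why: Yamaguchi esterification should acylate the remaining hindered C8 hydroxyl with retention at C8, the α-quaternary epoxy acid being unable to epimerise, so that C8–OH is never left free next to the C12 and C14 carbonyls for long.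

Step 19
Reactants: 28 C8 epoxyangelate
Product: 29 C3 alcohol
Conditions: camphorsulfonic acid (cat.), MeOH/CH2Cl2, 0 °C
Reagents that add atoms: none
Why: Acid-catalysed methanolysis should remove the primary silyl ether at C3 much faster than the hindered secondary allylic one at C2, and the ester-deactivated oxirane should survive these mild conditions.

Step 20
Reactants: 29 C3 alcohol
Product: 30 C3 aldehyde
Conditions: Dess–Martin periodinane, NaHCO3, CH2Cl2, 0 °C
Reagents that add atoms: none
Why: Buffered Dess–Martin oxidation avoids base, so the C2 centre (alpha to the new aldehyde and gamma to the enoate) should be kept, and the aldehyde is carried on crude.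

Step 21
Reactants: 30 C3 aldehyde
Product: 31 C3 acid
Conditions: NaClO2, NaH2PO4, 2-methyl-2-butene, tBuOH/H2O, 0 °C
Reagents that add atoms: sodium chlorite, [Na+].[O-]Cl=O
Why: Pinnick oxidation at pH 3–4 with a hypochlorite scavenger should give the acid without epimerising C2 or touching the alkenyl iodide, the alkenes and the oxirane.

Step 22
Reactants: 31 C3 acid
Product: 32 stannyl acid
Conditions: (Bu3Sn)2, PdCl2(PPh3)2 (cat.), iPr2NEt, THF, 40 °C, dark
Reagents that add atoms: hexabutylditin, CCCC[Sn](CCCC)(CCCC)[Sn](CCCC)(CCCC)CCCC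
Why: Palladium-catalysed iodine–tin exchange with the ditin should replace iodine with retention of the Z geometry, and it is run before the thioester is made because zerovalent palladium inserts into carbon–iodine bonds far faster than it ionises the hindered allylic C9 acetate.

Step 23
Reactants: 32 stannyl acid
Product: 33 seco C3 thioester C4 alkenylstannane
Conditions: EtSH, DCC, DMAP (cat.), CH2Cl2, −20 to 0 °C
Reagents that add atoms: ethanethiol, CCS
Why: Steglich thioesterification at low temperature with only catalytic DMAP should give the S-ethyl thioester without epimerising C2, without protodestannylation and without eliminating the β-acetoxy lactone.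

Step 24
Reactants: 33 seco C3 thioester C4 alkenylstannane
Product: 34 macrocyclic C3 enone
Conditions: Pd2(dba)3 (cat.), tri(2-furyl)phosphine, CuOP(O)Ph2 (3 equiv), THF, 40 °C, 0.001 M, syringe-pump addition
Reagents that add atoms: none
Why: Zerovalent palladium inserts into the C3–S bond of the thioester with the help of CuOP(O)Ph2, which takes up the thiolate and the tin residue, the Z alkenyl group passes from tin to palladium with retention, and reductive elimination forms the C3–C4 bond. The closest known reaction is the Liebeskind–Srogl ketone synthesis from thioesters and alkenylstannanes under base-free conditions, here run intramolecularly at high dilution. The ten-membered carbocycle closes head to tail through an eleven-membered acyl(alkenyl)palladium intermediate, a cross-coupling macrocyclisation outside the Baldwin scheme, and the two ring alkenes that are cis within the ring (C1=C10 and C4=C5) together with the lactone pre-fold the chain. No stereocentre is formed. The step needs retention of the Z stannane geometry and an intact C2 centre, both secured by the neutral medium, and it needs C–S insertion to win over ionisation of the allylic C9 acetate and the allylic lactone oxygen at C6, which the weakly donating tri(2-furyl)phosphine and the copper-assisted thioester activation should ensure.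

Step 25
Reactants: 34 macrocyclic C3 enone
Product: 35 (3R) allylic alcohol
Conditions: NaBH4, CeCl3·7H2O, MeOH, −78 °C
Reagents that add atoms: none
Why: Luche reduction should add hydride to the C3 carbonyl only (1,2-mode) and anti to the C2 silyloxy group in the Felkin–Anh sense, giving the (3R) alcohol that is syn to the C2 oxygen, with acetates, lactone and oxirane untouched at −78 °C.

Step 26
Reactants: 35 (3R) allylic alcohol
Product: 36 C3 mesylate
Conditions: Ms2O, Et3N, CH2Cl2, −20 °C
Reagents that add atoms: methanesulfonic anhydride, CS(=O)(=O)OS(C)(=O)=O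
Why: Sulfonylation with the anhydride activates O3 with retention and avoids chloride, which could displace the allylic mesylate, and the crude mesylate is used directly.

Step 27
Reactants: 36 C3 mesylate
Product: 38 CNP0604635.2, via epoxide acetate 37 (not isolated)
Conditions: Bu4NF, THF, 0 °C; then DBU, 0 °C to rt
Reagents that add atoms: none
Why: Fluoride desilylation frees the C2 alkoxide, which displaces the adjacent allylic mesylate in an intramolecular Williamson reaction (3-exo-tet) with inversion at C3 and retention at C2 to give the cis (2R,3S) oxirane, and DBU then removes acetic acid from the β-acetoxy lactone by E1cB elimination to unveil the C11=C13 methylene.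

Compound list
1 | angelic acid, (Z)-2-methylbut-2-enoic acid | C/C=C(/C)C(=O)O | starting material
2 | angelyl alcohol, (Z)-2-methylbut-2-en-1-ol | C/C=C(/C)CO | intermediate
3 | [(2R,3S)-2,3-dimethyloxiran-2-yl]methanol | OC[C@@]1(C)O[C@H]1C | intermediate
4 | (2S,3S)-2,3-dimethyloxirane-2-carboxylic acid (epoxyangelic acid) | OC(=O)[C@@]1(C)O[C@H]1C | intermediate
5 | methyl (S)-2,2-dimethyl-1,3-dioxolane-4-carboxylate | COC(=O)[C@@H]1COC(C)(C)O1 | starting material
6 | methyl (S)-2,3-dihydroxypropanoate | COC(=O)[C@@H](O)CO | intermediate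
7 | methyl (S)-2,3-bis(tert-butyldimethylsilyloxy)propanoate | COC(=O)[C@@H](O[Si](C)(C)C(C)(C)C)CO[Si](C)(C)C(C)(C)C | intermediate
8 | (S)-2,3-bis(tert-butyldimethylsilyloxy)propanal | O=C[C@@H](O[Si](C)(C)C(C)(C)C)CO[Si](C)(C)C(C)(C)C | intermediate
9 | dimethyl (4R,5R)-2,2-dimethyl-1,3-dioxolane-4,5-dicarboxylate | COC(=O)[C@@H]1OC(C)(C)O[C@H]1C(=O)OC | starting material
10 | (4R,5R)-5-(methoxycarbonyl)-2,2-dimethyl-1,3-dioxolane-4-carboxylic acid | OC(=O)[C@@H]1OC(C)(C)O[C@H]1C(=O)OC | intermediate
11 | isobutyl carbonic mixed anhydride of 10 | CC(C)COC(=O)OC(=O)[C@@H]1OC(C)(C)O[C@H]1C(=O)OC | intermediate (not isolated)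
12 | methyl (4R,5R)-5-(2-diazoacetyl)-2,2-dimethyl-1,3-dioxolane-4-carboxylate | [N-]=[N+]=CC(=O)[C@@H]1OC(C)(C)O[C@H]1C(=O)OC | intermediate
13 | methyl (4R,5S)-2,2-dimethyl-5-(2-oxoethenyl)-1,3-dioxolane-4-carboxylate (ketene) | O=C=C[C@@H]1OC(C)(C)O[C@H]1C(=O)OC | intermediate (not isolated)
14 | methyl (4R,5S)-5-(2-methoxy-2-oxoethyl)-2,2-dimethyl-1,3-dioxolane-4-carboxylate | COC(=O)C[C@@H]1OC(C)(C)O[C@H]1C(=O)OC | intermediate
15 | (4R,5S)-5-(2-methoxy-2-oxoethyl)-2,2-dimethyl-1,3-dioxolane-4-carboxylic acid | COC(=O)C[C@@H]1OC(C)(C)O[C@H]1C(=O)O | intermediate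
16 | aldol adduct: 15 carrying at C10 the CH(OH)–C2(OTBS)–C3H2OTBS chain of 8 (epimers at C10 and C1) | OC(=O)[C@@H]1OC(C)(C)O[C@H]1C(C(=O)OC)C(O)[C@@H](O[Si](C)(C)C(C)(C)C)CO[Si](C)(C)C(C)(C)C | intermediate (not isolated)
17 | O-acetyl derivative of 16 with the carboxyl group as its mixed acetic anhydride | CC(=O)OC(=O)[C@@H]1OC(C)(C)O[C@H]1C(C(=O)OC)C(OC(C)=O)[C@@H](O[Si](C)(C)C(C)(C)C)CO[Si](C)(C)C(C)(C)C | intermediate (not isolated)
18 | (4R,5S)-5-[(2E,4R)-4,5-bis(tert-butyldimethylsilyloxy)-1-methoxy-1-oxopent-2-en-2-yl]-2,2-dimethyl-1,3-dioxolane-4-carboxylic acid | OC(=O)[C@@H]1OC(C)(C)O[C@H]1/C(C(=O)OC)=C\[C@@H](O[Si](C)(C)C(C)(C)C)CO[Si](C)(C)C(C)(C)C | intermediate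
19 | (S)-5-(hydroxymethyl)furan-2(5H)-one | O=C1O[C@@H](C=C1)CO | starting material
20 | lactone alcohol: (4S,5S)-5-(hydroxymethyl)-4-{(4S,5S)-5-[(2E,4R)-4,5-bis(tert-butyldimethylsilyloxy)-1-methoxy-1-oxopent-2-en-2-yl]-2,2-dimethyl-1,3-dioxolan-4-yl}dihydrofuran-2(3H)-one (6,7-trans lactone, 8,9-trans acetonide) | C1C(=O)O[C@H](CO)[C@H]1[C@@H]2OC(C)(C)O[C@H]2/C(C(=O)OC)=C\[C@@H](O[Si](C)(C)C(C)(C)C)CO[Si](C)(C)C(C)(C)C | intermediate
21 | C5 aldehyde: 20 with CHO in place of CH2OH on C6 | C1C(=O)O[C@H](C=O)[C@H]1[C@@H]2OC(C)(C)O[C@H]2/C(C(=O)OC)=C\[C@@H](O[Si](C)(C)C(C)(C)C)CO[Si](C)(C)C(C)(C)C | intermediate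
22 | Z alkenyl iodide: 20 with (Z)-CH=C(CH3)I on C6 (C6 cis to iodine) | C1C(=O)O[C@H](/C=C(/C)I)[C@H]1[C@@H]2OC(C)(C)O[C@H]2/C(C(=O)OC)=C\[C@@H](O[Si](C)(C)C(C)(C)C)CO[Si](C)(C)C(C)(C)C | intermediate
23 | hydroxymethyl lactone: 22 with CH2OH (C13) on C11 | OCC1C(=O)O[C@H](/C=C(/C)I)[C@H]1[C@@H]2OC(C)(C)O[C@H]2/C(C(=O)OC)=C\[C@@H](O[Si](C)(C)C(C)(C)C)CO[Si](C)(C)C(C)(C)C | intermediate (not isolated)
24 | acetoxymethyl lactone: 22 with CH2OAc (C13) on C11 | CC(=O)OCC1C(=O)O[C@H](/C=C(/C)I)[C@H]1[C@@H]2OC(C)(C)O[C@H]2/C(C(=O)OC)=C\[C@@H](O[Si](C)(C)C(C)(C)C)CO[Si](C)(C)C(C)(C)C | intermediate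
25 | 8,9-diol: 24 without the isopropylidene group, (8S,9S) syn diol | CC(=O)OCC1C(=O)O[C@H](/C=C(/C)I)[C@H]1[C@H](O)[C@@H](O)/C(C(=O)OC)=C\[C@@H](O[Si](C)(C)C(C)(C)C)CO[Si](C)(C)C(C)(C)C | intermediate
26 | C9 acetate: 25 acetylated on O9, C8 hydroxyl free | CC(=O)OCC1C(=O)O[C@H](/C=C(/C)I)[C@H]1[C@H](O)[C@@H](OC(C)=O)/C(C(=O)OC)=C\[C@@H](O[Si](C)(C)C(C)(C)C)CO[Si](C)(C)C(C)(C)C | intermediate
27 | (2S,3S)-2,3-dimethyloxirane-2-carboxylic 2,4,6-trichlorobenzoic anhydride | O=C(OC(=O)[C@@]1(C)O[C@H]1C)c1c(Cl)cc(Cl)cc1Cl | intermediate (not isolated)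
28 | C8 epoxyangelate: 26 esterified on O8 with acid 4 | CC(=O)OCC1C(=O)O[C@H](/C=C(/C)I)[C@H]1[C@H](OC(=O)[C@@]2(C)O[C@H]2C)[C@@H](OC(C)=O)/C(C(=O)OC)=C\[C@@H](O[Si](C)(C)C(C)(C)C)CO[Si](C)(C)C(C)(C)C | intermediate
29 | C3 alcohol: 28 with C3 as CH2OH (C2 silyl ether kept) | CC(=O)OCC1C(=O)O[C@H](/C=C(/C)I)[C@H]1[C@H](OC(=O)[C@@]2(C)O[C@H]2C)[C@@H](OC(C)=O)/C(C(=O)OC)=C\[C@@H](O[Si](C)(C)C(C)(C)C)CO | intermediate
30 | C3 aldehyde: 29 with C3 as CHO | CC(=O)OCC1C(=O)O[C@H](/C=C(/C)I)[C@H]1[C@H](OC(=O)[C@@]2(C)O[C@H]2C)[C@@H](OC(C)=O)/C(C(=O)OC)=C\[C@@H](O[Si](C)(C)C(C)(C)C)C=O | intermediate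
31 | C3 acid: 29 with C3 as CO2H | CC(=O)OCC1C(=O)O[C@H](/C=C(/C)I)[C@H]1[C@H](OC(=O)[C@@]2(C)O[C@H]2C)[C@@H](OC(C)=O)/C(C(=O)OC)=C\[C@@H](O[Si](C)(C)C(C)(C)C)C(O)=O | intermediate
32 | stannyl acid: 31 with SnBu3 in place of iodine (Z, C6 cis to tin) | CC(=O)OCC1C(=O)O[C@H](/C=C(/C)[Sn](CCCC)(CCCC)CCCC)[C@H]1[C@H](OC(=O)[C@@]2(C)O[C@H]2C)[C@@H](OC(C)=O)/C(C(=O)OC)=C\[C@@H](O[Si](C)(C)C(C)(C)C)C(O)=O | intermediate
33 | seco precursor: S-ethyl thioester of 32 (C3 thioester, Z C4 alkenylstannane, C2 (R) silyl ether, 1(10)E enoate, 9-acetate, 8-epoxyangelate, 6,12-lactone with C11–CH2OAc) | CC(=O)OCC1C(=O)O[C@H](/C=C(/C)[Sn](CCCC)(CCCC)CCCC)[C@H]1[C@H](OC(=O)[C@@]2(C)O[C@H]2C)[C@@H](OC(C)=O)/C(C(=O)OC)=C\[C@@H](O[Si](C)(C)C(C)(C)C)C(=O)SCC | intermediate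
34 | macrocyclic enone: ten-membered ring closed at C3–C4, C3 ketone, C2 (R) silyl ether, 4Z and 1(10)E alkenes, other groups as in 33 | CC(=O)OCC1C(=O)O[C@@H]2/C=C(/C)C(=O)[C@H](O[Si](C)(C)C(C)(C)C)/C=C(/C(=O)OC)[C@H](OC(C)=O)[C@@H](OC(=O)[C@@]3(C)O[C@H]3C)[C@@H]12 | intermediate
35 | (3R) allylic alcohol of 34 (2R,3R, syn to the C2 silyl ether) | CC(=O)OCC1C(=O)O[C@@H]2/C=C(/C)[C@@H](O)[C@H](O[Si](C)(C)C(C)(C)C)/C=C(/C(=O)OC)[C@H](OC(C)=O)[C@@H](OC(=O)[C@@]3(C)O[C@H]3C)[C@@H]12 | intermediate
36 | C3 methanesulfonate of 35 | CC(=O)OCC1C(=O)O[C@@H]2/C=C(/C)[C@@H](OS(C)(=O)=O)[C@H](O[Si](C)(C)C(C)(C)C)/C=C(/C(=O)OC)[C@H](OC(C)=O)[C@@H](OC(=O)[C@@]3(C)O[C@H]3C)[C@@H]12 | intermediate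
37 | epoxide acetate: 38 with C11–CH2OAc in place of the C11=C13 methylene, cis (2R,3S) oxirane | CC(=O)OCC1C(=O)O[C@@H]2/C=C(/C)[C@@H]3O[C@@H]3/C=C(/C(=O)OC)[C@H](OC(C)=O)[C@@H](OC(=O)[C@@]3(C)O[C@H]3C)[C@@H]12 | intermediate (not isolated)
38 | CNP0604635.2 | C=C1C(=O)O[C@@H]2/C=C(/C)[C@@H]3O[C@@H]3/C=C(/C(=O)OC)[C@H](OC(C)=O)[C@@H](OC(=O)[C@@]3(C)O[C@H]3C)[C@@H]12 | target

Total step count: 27. Longest linear sequence: 21 steps (steps 7 to 27, from 9).

Steps most likely to fail

Step 24. Ring closure to a ten-membered ring may lose to intermolecular coupling, and the alkenylstannane may be consumed by protodestannylation or copper-mediated homocoupling before it transmetalates. The fallback sets out from aldehyde 30, which already holds the C3 aldehyde and the Z C4 alkenyl iodide: an intramolecular Nozaki–Hiyama–Kishi reaction (CrCl2, NiCl2 cat., DMSO/THF, high dilution, rt) should close the same C3–C4 bond to give the macrocyclic allylic alcohol F1 as both C3 epimers, and Dess–Martin oxidation of F1 comes back to the route at enone 34.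

Step 17. The anhydride may fail to distinguish the C9 from the C8 hydroxyl (poor site selectivity), and the acetyl group may migrate between the two oxygens. The fallback sets out from diol 25: trimethyl orthoacetate and pyridinium p-toluenesulfonate should convert it into the cyclic orthoacetate F2, and brief hydrolysis in aqueous acetic acid opens F2 to the hydroxy acetate by collapse of a hemi-orthoester, a process that places the acyl group on the more hindered oxygen and is therefore complementary to direct acylation; if step 17 fails by acetylating O8, this should leave the acetate on O9, and the route is rejoined at 26.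

Step 25. Hydride delivery to the macrocyclic enone may follow the ring conformation and not the Felkin–Anh preference, so that the (3S) alcohol predominates (reversed facial selectivity), which by the mesylate route would give the trans oxirane. The fallback sets out from 34: the (3S) allylic alcohol F3 formed in that case is converted by an Appel reaction (PPh3, CBr4, 2,6-lutidine, CH2Cl2, 0 °C) into the (3R) allylic bromide F4 with inversion; Bu4NF then frees the C2 alkoxide, which displaces bromide with a second inversion, and the route comes back at the cis epoxide 37, which DBU takes on to 38.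

Further compounds
F1 | step 24 | macrocyclic C3 allylic alcohol, both C3 epimers, otherwise as 35 | CC(=O)OCC1C(=O)O[C@@H]2/C=C(/C)C(O)[C@H](O[Si](C)(C)C(C)(C)C)/C=C(/C(=O)OC)[C@H](OC(C)=O)[C@@H](OC(=O)[C@@]3(C)O[C@H]3C)[C@@H]12
F2 | step 17 | 8,9-cyclic orthoacetate of 25 (2-methoxy-2-methyl-1,3-dioxolane, trans on C8/C9) | CC(=O)OCC1C(=O)O[C@H](/C=C(/C)I)[C@H]1[C@@H]2OC(C)(OC)O[C@H]2/C(C(=O)OC)=C\[C@@H](O[Si](C)(C)C(C)(C)C)CO[Si](C)(C)C(C)(C)C
F3 | step 25 | (3S) allylic alcohol, the C3 epimer of 35 | CC(=O)OCC1C(=O)O[C@@H]2/C=C(/C)[C@H](O)[C@H](O[Si](C)(C)C(C)(C)C)/C=C(/C(=O)OC)[C@H](OC(C)=O)[C@@H](OC(=O)[C@@]3(C)O[C@H]3C)[C@@H]12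
F4 | step 25 | (3R) allylic bromide, bromine in place of the C3 hydroxyl of 35 | CC(=O)OCC1C(=O)O[C@@H]2/C=C(/C)[C@@H](Br)[C@H](O[Si](C)(C)C(C)(C)C)/C=C(/C(=O)OC)[C@H](OC(C)=O)[C@@H](OC(=O)[C@@]3(C)O[C@H]3C)[C@@H]12
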